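**Strategy.** The route disconnects the side chain between the benzylic methylene C1' on the quinone ring and the olefinic carbon C2'. The key step is a one-pot, three-component union: zirconium-catalysed syn-methylalumination of a terminal alkyne, then palladium-catalysed coupling of the resulting (E)-alkenylalane with a tetramethoxybenzyl chloride. It forms the C3'–CH3 bond, the (E)-C2'=C3' geometry and the C1'–C2' bond in one operation, exploiting the methyl-branched allyl link between the quinone ring and the trimethylcyclohexene ring. The alkyne carries both stereocentres of that ring, set by an enantioselective Ireland–Claisen rearrangement of geranyl propionate; ring-closing metathesis then closes the ring. Oxidative demethylation and selective hydrolysis finish the hydroxymethoxyquinone.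

Key step: step 9

Assumption (step 1): the (S,S)-antipode of the boron controller with i-Pr2NEt in CH2Cl2 is taken to give the O-boron enolate with methyl cis to O–B and to select the face leading to the (2S,3R)-acid; this assignment is not secured, and since both antipodes of the bis-sulfonamide are available, a reversed sense would be met by using the (R,R)-antipode with no other change.

**Step 1**
Reactants: 1 geranyl propionate [(2E)-3,7-dimethylocta-2,6-dien-1-yl propanoate]
Product: 4 (2S,3R)-3-ethenyl-2,3,7-trimethyloct-6-enoic acid, via boron ketene acetal 2 (not isolated), via acyloxyborane 3 (not isolated)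
Conditions: (1S,2S)-N,N'-bis[3,5-bis(trifluoromethyl)benzenesulfonyl]-1,2-diphenylethane-1,2-diamine, BBr3, CH2Cl2, rt, then evacuation; 1, i-Pr2NEt, CH2Cl2, −78 °C → rt; aq. HCl work-up
Reagents that add atoms: none
Why: Enantioselective Ireland–Claisen rearrangement of an O-boron ester enolate through a chair transition state, in which the enolate methyl (cis to O–B) is equatorial and the (E)-geranyl terminus places its methyl axial and the homoprenyl chain equatorial, which should set the (2S*,3R*) relation of the new tertiary and quaternary centres, while the C2-symmetric bis-sulfonamide ligand on boron selects the enolate face and so the absolute configuration.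

**Step 2**
Reactants: 4 (2S,3R)-3-ethenyl-2,3,7-trimethyloct-6-enoic acid
Product: 6 (3S,4R)-4-ethenyl-3,4,8-trimethylnon-7-en-2-one, via dilithium gem-diolate 5 (not isolated)
Conditions: MeLi (3 equiv), Et2O, 0 °C → rt; inverse quench into cold aq. HCl
Reagents that add atoms: methyllithium, C[Li]
Why: Addition of methyllithium to the lithium carboxylate should stop at the dilithium gem-diolate, which releases the methyl ketone only on acidic work-up, so no tertiary alcohol forms and the α-stereocentre is not enolised.

**Step 3**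
Reactants: 6 (3S,4R)-4-ethenyl-3,4,8-trimethylnon-7-en-2-one
Product: 7 (3R,4R)-4-ethenyl-2,3,4,8-tetramethylnona-1,7-diene
Conditions: Ph3PCH3Br, KN(SiMe3)2, THF, 0 °C → rt
Reagents that add atoms: methyltriphenylphosphonium bromide (as its ylide), C[P+](c1ccccc1)(c1ccccc1)c1ccccc1.[Br-]
Why: Wittig methylenation with the salt-free ylide should convert the methyl ketone into the isopropenyl group, the hindered α-CH next to the quaternary carbon being deprotonated too slowly for epimerisation (the descriptor at C3 changes only through the priority rules).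

**Step 4**
Reactants: 7 (3R,4R)-4-ethenyl-2,3,4,8-tetramethylnona-1,7-diene
Product: 8 (4R)-4,8-dimethyl-4-[(2R)-3-methylbut-3-en-2-yl]non-7-enal
Conditions: Rh(acac)(CO)2 (1 mol %), Xantphos (2 mol %), CO/H2 (1:1, 10 bar), toluene, 60 °C
Reagents that add atoms: carbon monoxide, [C-]#[O+]
Why: Rhodium-catalysed hydroformylation with a wide-bite-angle diphosphine should give the linear aldehyde at the monosubstituted vinyl group, which sits on a quaternary carbon and cannot isomerise, while the hindered 1,1-disubstituted and trisubstituted olefins react far more slowly.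

**Step 5**
Reactants: 8 (4R)-4,8-dimethyl-4-[(2R)-3-methylbut-3-en-2-yl]non-7-enal
Product: 9 3-[(1R,2S)-1,2,3-trimethylcyclohex-3-en-1-yl]propanal
Conditions: second-generation Hoveyda–Grubbs catalyst (5 mol %), toluene, 80 °C, argon sparge
Reagents that add atoms: none
Why: Ring-closing metathesis, in which the ruthenium alkylidene formed at the prenyl-type olefin (loss of 2-methylpropene) should close onto the isopropenyl group to give the six-membered ring with its trisubstituted C=C, the aldehyde and both stereocentres being untouched.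

**Step 6**
Reactants: 9 3-[(1R,2S)-1,2,3-trimethylcyclohex-3-en-1-yl]propanal
Product: 10 (5R,6S)-5-(but-3-yn-1-yl)-1,5,6-trimethylcyclohex-1-ene
Conditions: dimethyl (1-diazo-2-oxopropyl)phosphonate, K2CO3, MeOH, 0 °C → rt
Reagents that add atoms: dimethyl (1-diazo-2-oxopropyl)phosphonate, CC(=O)C(=[N+]=[N-])P(=O)(OC)OC
Why: Seyferth–Gilbert homologation in the Ohira–Bestmann variant should convert the non-epimerisable aldehyde into the terminal alkyne with one added carbon under mild carbonate conditions.

**Step 7**
Reactants: 11 1,2,4,5-tetramethoxybenzene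
Product: 13 (2,3,5,6-tetramethoxyphenyl)methanol, via aryllithium 12 (not isolated)
Conditions: n-BuLi, TMEDA, THF, 0 °C; then (CH2O)n, 0 °C → rt; H2O quench
Reagents that add atoms: formaldehyde (as paraformaldehyde), C=O
Why: Directed ortho-lithiation at a ring C–H flanked by two methoxy groups (both ring hydrogens are equivalent) followed by addition of the aryllithium to formaldehyde should give the benzylic alcohol.

**Step 8**
Reactants: 13 (2,3,5,6-tetramethoxyphenyl)methanol
Product: 14 3-(chloromethyl)-1,2,4,5-tetramethoxybenzene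
Conditions: SOCl2, pyridine, CH2Cl2, 0 °C
Reagents that add atoms: thionyl chloride, ClS(Cl)=O
Why: Chlorination of the electron-rich benzylic alcohol through its chlorosulfite under buffered conditions should give the benzyl chloride without acid-promoted self-condensation.

**Step 9**
Reactants: 10 (5R,6S)-5-(but-3-yn-1-yl)-1,5,6-trimethylcyclohex-1-ene, 14 3-(chloromethyl)-1,2,4,5-tetramethoxybenzene
Product: 16 1,2,4,5-tetramethoxy-3-{(2E)-3-methyl-5-[(1R,2S)-1,2,3-trimethylcyclohex-3-en-1-yl]pent-2-en-1-yl}benzene, via (E)-alkenylalane 15 (not isolated)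
Conditions: AlMe3 (2.5 equiv), Cp2ZrCl2 (0.25 equiv), CH2Cl2, 0 °C → rt; volatiles removed in vacuo; then 14, Pd(PPh3)4 (5 mol %), THF, rt
Reagents that add atoms: trimethylaluminium, C[Al](C)C
Why: The Cp2ZrCl2/AlMe3 system adds methyl and metal across the terminal alkyne in a syn fashion with methyl on the internal carbon, giving the (E)-2-methylalkenyl dimethylalane 15; zerovalent palladium then inserts into the C–Cl bond of 14, the alkenyl group passes from aluminium to palladium with retention, and reductive elimination forms the C1'–C2' bond. The closest known reaction type is the Negishi zirconium-catalysed methylalumination followed by palladium-catalysed alkenylalane–benzyl chloride cross-coupling, as used for prenylated quinone side chains. No ring is closed and no stereocentre is created; the (E)-geometry of C2'=C3' follows from syn-addition plus retention. The step needs methyl delivery to the internal alkyne carbon, reaction at the alkyne and not at the ring olefin, and transfer of the alkenyl and not a methyl group to palladium. These should be secured by the terminal alkyne, by the inertness of the trisubstituted ring olefin to carboalumination, by the faster transmetalation of the sp2 C–Al bond, and by removal of excess AlMe3 before the coupling. The benzyl chloride, flanked by two methoxy groups, is a reactive electrophile that has no β-hydrogen to lose.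

**Step 10**
Reactants: 16 1,2,4,5-tetramethoxy-3-{(2E)-3-methyl-5-[(1R,2S)-1,2,3-trimethylcyclohex-3-en-1-yl]pent-2-en-1-yl}benzene
Product: 17 2,5-dimethoxy-3-{(2E)-3-methyl-5-[(1R,2S)-1,2,3-trimethylcyclohex-3-en-1-yl]pent-2-en-1-yl}cyclohexa-2,5-diene-1,4-dione
Conditions: (NH4)2Ce(NO3)6 (2.5 equiv), MeCN/H2O, 0 °C
Reagents that add atoms: water, O
Why: Oxidative demethylation by tetravalent cerium (arene radical cation, attack of water at a para pair of methoxy-bearing carbons, loss of two methanol) should give the para-quinone, both para pairs leading to the same 2,5-dimethoxy-3-alkyl quinone by the symmetry of the arene, with the trisubstituted olefins left intact at 0 °C.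

**Step 11**
Reactants: 17 2,5-dimethoxy-3-{(2E)-3-methyl-5-[(1R,2S)-1,2,3-trimethylcyclohex-3-en-1-yl]pent-2-en-1-yl}cyclohexa-2,5-diene-1,4-dione
Product: 18 metachromin C, 2-hydroxy-5-methoxy-3-{(2E)-3-methyl-5-[(1R,2S)-1,2,3-trimethylcyclohex-3-en-1-yl]pent-2-en-1-yl}cyclohexa-2,5-diene-1,4-dione
Conditions: KOH (aq), MeOH, 0 °C → rt; then dilute HCl
Reagents that add atoms: potassium hydroxide, [K+].[OH-]
Why: Vinylogous ester saponification by addition–elimination should occur at the C2 methoxy, which is flanked by the alkyl group and C1=O, twisted out of conjugation and therefore the more electrophilic site, and the hydroxyquinone anion then resists a second hydrolysis so the C5 methoxy is kept.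

**Compound list**
1 | geranyl propionate, (2E)-3,7-dimethylocta-2,6-dien-1-yl propanoate | CCC(=O)OC/C=C(\C)CCC=C(C)C | starting material
2 | boron ketene acetal of 1 (not isolated), methyl cis to O–B, boron in a (4S,5S)-1,3-bis{[3,5-bis(trifluoromethyl)phenyl]sulfonyl}-4,5-diphenyl-1,3,2-diazaborolidine | C/C=C(/OC/C=C(\C)CCC=C(C)C)OB1N(S(=O)(=O)c2cc(cc(c2)C(F)(F)F)C(F)(F)F)[C@@H](c2ccccc2)[C@H](c2ccccc2)N1S(=O)(=O)c1cc(cc(c1)C(F)(F)F)C(F)(F)F | intermediate
3 | acyloxyborane (not isolated), (4S,5S)-diazaborolidin-2-yl (2S,3R)-3-ethenyl-2,3,7-trimethyloct-6-enoate | C=C[C@@](C)(CCC=C(C)C)[C@H](C)C(=O)OB1N(S(=O)(=O)c2cc(cc(c2)C(F)(F)F)C(F)(F)F)[C@@H](c2ccccc2)[C@H](c2ccccc2)N1S(=O)(=O)c1cc(cc(c1)C(F)(F)F)C(F)(F)F | intermediate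
4 | (2S,3R)-3-ethenyl-2,3,7-trimethyloct-6-enoic acid | C=C[C@@](C)(CCC=C(C)C)[C@H](C)C(=O)O | intermediate
5 | dilithium (3S,4R)-4-ethenyl-3,4,8-trimethylnon-7-ene-2,2-diolate (not isolated) | C=C[C@@](C)(CCC=C(C)C)[C@H](C)C(C)(O[Li])O[Li] | intermediate
6 | (3S,4R)-4-ethenyl-3,4,8-trimethylnon-7-en-2-one | C=C[C@@](C)(CCC=C(C)C)[C@H](C)C(C)=O | intermediate
7 | (3R,4R)-4-ethenyl-2,3,4,8-tetramethylnona-1,7-diene | C=C[C@@](C)(CCC=C(C)C)[C@H](C)C(C)=C | intermediate
8 | (4R)-4,8-dimethyl-4-[(2R)-3-methylbut-3-en-2-yl]non-7-enal | O=CCC[C@@](C)(CCC=C(C)C)[C@H](C)C(C)=C | intermediate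
9 | 3-[(1R,2S)-1,2,3-trimethylcyclohex-3-en-1-yl]propanal | O=CCC[C@@]1(C)CCC=C(C)[C@H]1C | intermediate
10 | (5R,6S)-5-(but-3-yn-1-yl)-1,5,6-trimethylcyclohex-1-ene | C#CCC[C@@]1(C)CCC=C(C)[C@H]1C | intermediate
11 | 1,2,4,5-tetramethoxybenzene | COc1cc(OC)c(OC)cc1OC | starting material
12 | (2,3,5,6-tetramethoxyphenyl)lithium (not isolated) | [Li]c1c(OC)c(OC)cc(OC)c1OC | intermediate
13 | (2,3,5,6-tetramethoxyphenyl)methanol | OCc1c(OC)c(OC)cc(OC)c1OC | intermediate
14 | 3-(chloromethyl)-1,2,4,5-tetramethoxybenzene | ClCc1c(OC)c(OC)cc(OC)c1OC | intermediate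
15 | dimethyl{(1E)-2-methyl-4-[(1R,2S)-1,2,3-trimethylcyclohex-3-en-1-yl]but-1-en-1-yl}alumane (not isolated) | C[Al](C)/C=C(\C)CC[C@@]1(C)CCC=C(C)[C@H]1C | intermediate
16 | 1,2,4,5-tetramethoxy-3-{(2E)-3-methyl-5-[(1R,2S)-1,2,3-trimethylcyclohex-3-en-1-yl]pent-2-en-1-yl}benzene | COc1cc(OC)c(OC)c(C/C=C(\C)CC[C@@]2(C)CCC=C(C)[C@H]2C)c1OC | intermediate
17 | 2,5-dimethoxy-3-{(2E)-3-methyl-5-[(1R,2S)-1,2,3-trimethylcyclohex-3-en-1-yl]pent-2-en-1-yl}cyclohexa-2,5-diene-1,4-dione | COC1=CC(=O)C(OC)=C(C/C=C(\C)CC[C@@]2(C)CCC=C(C)[C@H]2C)C1=O | intermediate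
18 | metachromin C, 2-hydroxy-5-methoxy-3-{(2E)-3-methyl-5-[(1R,2S)-1,2,3-trimethylcyclohex-3-en-1-yl]pent-2-en-1-yl}cyclohexa-2,5-diene-1,4-dione | COC1=CC(=O)C(O)=C(C/C=C(\C)CC[C@@]2(C)CCC=C(C)[C@H]2C)C1=O | target

**Step count and risks**
Total step count: 11. Longest linear sequence: 9 steps (steps 1–6, then 9, 10 and 11); steps 7 and 8 make the aromatic partner.

Steps most likely to fail:

Step 1. The risk is incomplete control of the enolate geometry or of the enolate face by the boron ligand, which would erode the diastereomeric and enantiomeric purity or deliver the mirror-image series. The fallback sets out from 1 and uses the classical Ireland–Claisen rearrangement: LDA in THF/DMPU at −78 °C with Me3SiCl should give the (Z)-silyl ketene acetal {[(1Z)-1-{[(2E)-3,7-dimethylocta-2,6-dien-1-yl]oxy}prop-1-en-1-yl]oxy}(trimethyl)silane F1 (methyl cis to OSi). On warming this rearranges through the same chair to racemic trimethylsilyl (2S*,3R*)-3-ethenyl-2,3,7-trimethyloct-6-enoate F2, which is hydrolysed on work-up to racemic (2S*,3R*)-3-ethenyl-2,3,7-trimethyloct-6-enoic acid F3. Resolution by crystallisation of the 1-phenylethylammonium (2S,3R)-3-ethenyl-2,3,7-trimethyloct-6-enoate salt F4 (with the amine as a single enantiomer, whichever gives the less soluble salt of the wanted acid) and acidification returns to the route at 4.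

Step 5. The risk is slow initiation at two hindered olefins, so that catalyst decomposition and ruthenium-hydride olefin migration (with loss of the allylic stereocentre) outrun ring closure. The fallback sets out from 6 and replaces steps 3–5. Buffered m-CPBA epoxidation of the electron-rich trisubstituted olefin should give (3S,4R)-4-[2-(3,3-dimethyloxiran-2-yl)ethyl]-3,4-dimethylhex-5-en-2-one F5. Cleavage with H5IO6 in THF/H2O gives (4R,5S)-4-ethenyl-4,5-dimethyl-6-oxoheptanal F6. Intramolecular McMurry coupling with low-valent titanium (TiCl3, Zn–Cu couple, DME, reflux, high dilution) closes the ring to (5R,6R)-5-ethenyl-1,5,6-trimethylcyclohex-1-ene F7. Hydroformylation of its vinyl group under the conditions of step 4 returns to the route at 9.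

Step 11. The risk is poor site selectivity between the two vinylogous esters, or over-hydrolysis. The fallback sets out from 17: exhaustive saponification (NaOH aq., EtOH, then acid) should give 2,5-dihydroxy-3-{(2E)-3-methyl-5-[(1R,2S)-1,2,3-trimethylcyclohex-3-en-1-yl]pent-2-en-1-yl}cyclohexa-2,5-diene-1,4-dione F8. Acid-catalysed vinylogous Fischer esterification (MeOH, cat. H2SO4, rt) should then methylate the unhindered C5 oxygen next to C6–H and return to the route at 18.

**Further compounds**
F1 | step 1 | {[(1Z)-1-{[(2E)-3,7-dimethylocta-2,6-dien-1-yl]oxy}prop-1-en-1-yl]oxy}(trimethyl)silane | C/C=C(/OC/C=C(\C)CCC=C(C)C)O[Si](C)(C)C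
F2 | step 1 | trimethylsilyl (2S*,3R*)-3-ethenyl-2,3,7-trimethyloct-6-enoate (racemate, one enantiomer drawn) | C=C[C@@](C)(CCC=C(C)C)[C@H](C)C(=O)O[Si](C)(C)C
F3 | step 1 | (2S*,3R*)-3-ethenyl-2,3,7-trimethyloct-6-enoic acid (racemate, one enantiomer drawn) | C=C[C@@](C)(CCC=C(C)C)[C@H](C)C(=O)O
F4 | step 1 | 1-phenylethylammonium (2S,3R)-3-ethenyl-2,3,7-trimethyloct-6-enoate (amine drawn without its configuration) | C=C[C@@](C)(CCC=C(C)C)[C@H](C)C(=O)[O-].CC([NH3+])c1ccccc1
F5 | step 5 | (3S,4R)-4-[2-(3,3-dimethyloxiran-2-yl)ethyl]-3,4-dimethylhex-5-en-2-one (epoxide carbon as a mixture) | C=C[C@@](C)(CCC1OC1(C)C)[C@H](C)C(C)=O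
F6 | step 5 | (4R,5S)-4-ethenyl-4,5-dimethyl-6-oxoheptanal | C=C[C@@](C)(CCC=O)[C@H](C)C(C)=O
F7 | step 5 | (5R,6R)-5-ethenyl-1,5,6-trimethylcyclohex-1-ene | C=C[C@@]1(C)CCC=C(C)[C@H]1C
F8 | step 11 | 2,5-dihydroxy-3-{(2E)-3-methyl-5-[(1R,2S)-1,2,3-trimethylcyclohex-3-en-1-yl]pent-2-en-1-yl}cyclohexa-2,5-diene-1,4-dione | OC1=CC(=O)C(O)=C(C/C=C(\C)CC[C@@]2(C)CCC=C(C)[C@H]2C)C1=O
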